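(The numbers in the tables stem from a simulated flask from invented constants, noise included.)

**Follow J.** I need J in the flask at the asked time, so I want its late decay.

| setting | winter | flask |
|---|---|---|
| G | 0.050 M | 0.050 M |
| D | 0.15 M | 0.100 M |
| remark | run made earlier |  |
| time |  | 80 min |

winter run (percent of the G charged)

| time / min | J / % | E / % |
|---|---|---|
| 4.00 | 18.0 | 3.7 |
| 8.00 | 26.0 | 7.4 |
| 12.0 | 28.2 | 10.2 |
| 15.0 | 28.4 | 11.2 |
| 20.0 | 27.4 | 12.2 |
| 25.0 | 25.7 | 11.5 |

(standard deviation of a reading: 0.3 percentage points)

- equivalents of D to G, everything else as given, that leave most J at 80 min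
- the amount of J then, in percent of the G charged
- the amount of J with the amounts as given

- no earlier run changes the charge of D; that part of a forecast is a guess

**Winter ladder.** In the winter run, J reaches 18.0% by 4.00 min. Its highest reading is 28.4% at 15.0 min. E reads highest later, 12.2% at 20.0 min. Then comes the tail of J: the readings from 15.0 min to 25.0 min give a loss of 0.00999 min⁻¹, a lifetime of 100 min, longer than the run.

**Flask clock.** I treat the tail as pseudo-first-order in [D], a guess. The tail rate, J's fractional loss per minute past its top, scaled by the charge of D, is then 0.00666 min⁻¹ in the flask. By the same scaling I put the top of J in the flask at about 22.5 min, and the asked 80 min lies past that estimate.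

**My reckoning.** Integrating the tail gives [J] = [J]top exp(−rate × (t − ttop)). Carrying over the winter top reading as [J]top, a second guess, I expect 19.4% J in the flask at 80 min. I have no reckoning for the best charge.

**Forecast.** The forecast gives a best charge of 1.15 equiv, 28.5% J there and 23% J with the amounts as given, on this ground: “I assume each step is first order in D, which is a guess”.

**Result.** The flask gives 18.6% J; the best charge is 1.16 equiv, leaving 21.1%.

    G + D ⇌ Z + J (K = 2.00, k = 1.30 M⁻¹ min⁻¹)
    J + D ⇌ Z + Q (K = 0.670, k = 6.90 M⁻¹ min⁻¹)
    Q + D ⇌ Z + E (K = 0.700, k = 0.550 M⁻¹ min⁻¹)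
    Q → L (k = 0.0630 min⁻¹)

The forward step J + D alone gives J a half-life of 1.0 min at the charged concentrations, way back not counted, far shorter than 80 min. From the flask's 26.3% J at 40.0 min, the tail rate gives 20.1% at 80 min.

**Later reading.** For the same flask read at 5.0 h, the tail rate carries 18.6% down to 4.30%. The computed amount of J is 5.67%.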